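**Plan**

- The benzene ring of the target carries oxygen on C1 and C3 and the hydroxyalkyl chain on C5, the pattern of a folded tetraketide. The retrosynthesis first restores a carboxyl carbon on ring C4, then cuts the ring bond C4–C5 to an open-chain 3,5,7-trioxo ester (chain C2 = ring C4, chain C7 = ring C5).
- The open chain is cut at C6–C7 into the trianion of methyl 3,5-dioxohexanoate (from dehydroacetic acid) and the N-methoxy-N-methylamide of (R)-3-silyloxyoctadecanoic acid. The amide is used instead of the methyl ester so that the acylation is clean.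
- The C18 acid goes back to methyl 3-oxooctadecanoate, made from palmitoyl chloride and Meldrum's acid.
- Forward: the C18 chain is built and its ketone reduced, the chain is joined to the C6 unit, the only ring is closed by aldol aromatization, then the ester carbon is removed and the silyl ether cleaved.
- The single stereocentre (R carbinol) is set by RuCl2[(R)-BINAP] hydrogenation of the β-keto ester and lies outside every later reacting site.

Key step: step 7

Remark: compounds 11 and 12 are drawn as keto forms although they will exist as enol tautomers (12 also as ring diastereomers); this does not affect the outcome.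

**Step 1**
Reactants: 1 palmitoyl chloride (hexadecanoyl chloride); 2 Meldrum's acid (2,2-dimethyl-1,3-dioxane-4,6-dione)
Product: 4 methyl 3-oxooctadecanoate, via palmitoyl Meldrum's acid 3 (not isolated)
Conditions: pyridine, CH2Cl2, 0 °C → rt; dil. HCl wash; then MeOH, reflux
Reagents that add atoms: methanol, CO
Why: Pyridine-mediated C-acylation of Meldrum's acid followed by methanolysis with loss of acetone and CO2 (Oikawa–Yonemitsu β-keto ester synthesis) is the standard entry to long-chain methyl 3-oxoalkanoates.

**Step 2**
Reactants: 4 methyl 3-oxooctadecanoate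
Product: 5 methyl (3R)-3-hydroxyoctadecanoate
Conditions: RuCl2[(R)-BINAP] (cat.), H2 (about 50 atm), MeOH, 50 °C
Reagents that add atoms: none
Why: Noyori asymmetric hydrogenation, in which the β-keto ester chelates the divalent ruthenium centre through both carbonyls and the (R)-BINAP ligand directs hydride to one face, which for unbranched 3-oxoalkanoates should give the (3R)-carbinol, the only stereocentre of the target.

**Step 3**
Reactants: 5 methyl (3R)-3-hydroxyoctadecanoate
Product: 6 methyl (3R)-3-[(tert-butyldimethylsilyl)oxy]octadecanoate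
Conditions: TBSCl, imidazole, DMF, rt
Reagents that add atoms: tert-butyldimethylsilyl chloride (TBSCl), CC(C)(C)[Si](C)(C)Cl
Why: Imidazole-promoted silylation of a secondary alcohol (Corey conditions) installs an ether that blocks hemiketal, lactone and retro-aldol pathways in all later carbonyl chemistry.

**Step 4**
Reactants: 6 methyl (3R)-3-[(tert-butyldimethylsilyl)oxy]octadecanoate
Product: 7 (3R)-3-[(tert-butyldimethylsilyl)oxy]-N-methoxy-N-methyloctadecanamide
Conditions: MeNH(OMe)·HCl, iPrMgCl, THF, −20 → 0 °C
Reagents that add atoms: N,O-dimethylhydroxylamine hydrochloride, CNOC.Cl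
Why: Direct aminolysis of the methyl ester by the chloromagnesium amide of N,O-dimethylhydroxylamine (Weinreb amide formation) proceeds at low temperature, where the β-silyloxy group should not be eliminated.

**Step 5**
Reactants: 8 dehydroacetic acid (3-acetyl-4-hydroxy-6-methyl-2H-pyran-2-one)
Product: 9 methyl 3,5-dioxohexanoate
Conditions: Mg(OMe)2, MeOH, reflux; then dil. HCl
Reagents that add atoms: methanol, CO
Why: Methoxide opens the pyranone lactone and removes the 3-acetyl group by retro-Claisen cleavage as methyl acetate, while magnesium chelation protects the emerging 3,5-dioxo ester (the known magnesium methoxide degradation of dehydroacetic acid).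

**Step 6**
Reactants: 9 methyl 3,5-dioxohexanoate; 7 (3R)-3-[(tert-butyldimethylsilyl)oxy]-N-methoxy-N-methyloctadecanamide
Product: 11 methyl (9R)-9-[(tert-butyldimethylsilyl)oxy]-3,5,7-trioxotetracosanoate, via trilithium trianion of methyl 3,5-dioxohexanoate 10 (not isolated)
Conditions: 9 (2 equiv), LiN(iPr)2 (6.2 equiv), THF, 0 °C; then 7 (1 equiv), −78 → −20 °C; AcOH quench, aq. NaH2PO4 work-up; crude 11 taken on directly
Reagents that add atoms: none
Why: Claisen-type C-acylation of a β-polycarbonyl polyanion, in which the terminal C6 carbanion of trianion 10 is the most nucleophilic site and the N-methoxy-N-methylamide releases its ketone only on quench, so that neither over-addition nor proton transfer from an acidic product to unreacted trianion should interfere.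

**Step 7**
Reactants: 11 methyl (9R)-9-[(tert-butyldimethylsilyl)oxy]-3,5,7-trioxotetracosanoate
Product: 13 methyl 2-[(2R)-2-[(tert-butyldimethylsilyl)oxy]heptadecyl]-4,6-dihydroxybenzoate, via cyclic aldol adduct 12 (not isolated)
Conditions: KOH (1 M aq., excess), THF, 0 °C → rt, argon; then cold dil. HCl to pH 4
Reagents that add atoms: none
Why: Hydroxide converts 11 into its potassium polyenolate, whose doubly activated carbon C2 (between the ester and the C3 carbonyl) attacks the C7 ketone to form the C2–C7 bond and the cyclic β-hydroxy diketone 12; E1cB loss of hydroxide from 12 and tautomerization of the two remaining ring carbonyls then give the aromatic resorcylate, which drives the preceding equilibria forward. The transformation is the established intramolecular aldol aromatization of 3,5,7-triketo esters to β-resorcylic esters, a chemical imitation of the way alkylresorcinol-forming polyketide synthases fold a tetraketide. The benzene ring closes as a six-membered carbocycle by a 6-(enolendo)-exo-trig attack. No new stereocentre survives, because the ring stereocentres of 12 disappear on dehydration and the C9 carbinol is outside the reacting carbons. The selectivity required is aldol closure C2→C7 rather than Claisen closure C6→C1 (to an acylphloroglucinol) or O-acylation to a 4-hydroxy-2-pyranone; a potassium counter-ion in water does not chelate and activate the ester carbonyl as magnesium would, leaving the C7 ketone as the most electrophilic carbon, and the C9 silyl ether suppresses hemiketal formation at C5 and retro-aldol loss of the side chain.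

**Step 8**
Reactants: 13 methyl 2-[(2R)-2-[(tert-butyldimethylsilyl)oxy]heptadecyl]-4,6-dihydroxybenzoate
Product: 15 5-[(2R)-2-[(tert-butyldimethylsilyl)oxy]heptadecyl]benzene-1,3-diol, via silyl-protected resorcylic acid 14 (not isolated)
Conditions: KOH (excess), MeOH/H2O (degassed), reflux, argon; then cold dil. HCl to pH 4, brief warming to 50 °C
Reagents that add atoms: none
Why: Hot aqueous-methanolic KOH saponifies the hindered ester and the electron-rich β-resorcylic acid 14 then loses CO2 by ipso-protonation and decarboxylation, as in the classical conversion of orsellinate and olivetolate esters into orcinol and olivetol, while the retained silyl ether prevents lactonization of the 2-hydroxyalkyl acid to a dihydroisocoumarin.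

**Step 9**
Reactants: 15 5-[(2R)-2-[(tert-butyldimethylsilyl)oxy]heptadecyl]benzene-1,3-diol
Product: 16 5-[(2R)-2-hydroxyheptadecyl]benzene-1,3-diol
Conditions: HF·pyridine, THF/pyridine, 0 °C → rt
Reagents that add atoms: none
Why: Fluoride cleavage of the secondary alkyl silyl ether is driven by the strong Si–F bond, and the mildly acidic HF·pyridine avoids exposing the oxidation-prone resorcinol to basic fluoride and cannot affect the configurationally stable carbinol.

**Compound list**

1 | palmitoyl chloride (hexadecanoyl chloride) | CCCCCCCCCCCCCCCC(Cl)=O | starting material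
2 | Meldrum's acid (2,2-dimethyl-1,3-dioxane-4,6-dione) | CC1(C)OC(=O)CC(=O)O1 | starting material
3 | palmitoyl Meldrum's acid, 5-(1-hydroxyhexadecylidene)-2,2-dimethyl-1,3-dioxane-4,6-dione | CCCCCCCCCCCCCCCC(O)=C1C(=O)OC(C)(C)OC1=O | intermediate
4 | methyl 3-oxooctadecanoate | CCCCCCCCCCCCCCCC(=O)CC(=O)OC | intermediate
5 | methyl (3R)-3-hydroxyoctadecanoate | CCCCCCCCCCCCCCC[C@@H](O)CC(=O)OC | intermediate
6 | methyl (3R)-3-[(tert-butyldimethylsilyl)oxy]octadecanoate | CCCCCCCCCCCCCCC[C@@H](O[Si](C)(C)C(C)(C)C)CC(=O)OC | intermediate
7 | (3R)-3-[(tert-butyldimethylsilyl)oxy]-N-methoxy-N-methyloctadecanamide | CCCCCCCCCCCCCCC[C@@H](O[Si](C)(C)C(C)(C)C)CC(=O)N(C)OC | intermediate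
8 | dehydroacetic acid (3-acetyl-4-hydroxy-6-methyl-2H-pyran-2-one) | CC1=CC(O)=C(C(C)=O)C(=O)O1 | starting material
9 | methyl 3,5-dioxohexanoate | CC(=O)CC(=O)CC(=O)OC | intermediate
10 | trilithium trianion of methyl 3,5-dioxohexanoate (tris-enolate form) | [Li+].[Li+].[Li+].C=C([O-])C=C([O-])C=C([O-])OC | intermediate
11 | methyl (9R)-9-[(tert-butyldimethylsilyl)oxy]-3,5,7-trioxotetracosanoate | CCCCCCCCCCCCCCC[C@@H](O[Si](C)(C)C(C)(C)C)CC(=O)CC(=O)CC(=O)CC(=O)OC | intermediate
12 | cyclic aldol adduct, methyl 2-[(2R)-2-[(tert-butyldimethylsilyl)oxy]heptadecyl]-2-hydroxy-4,6-dioxocyclohexane-1-carboxylate (ring diastereomers) | CCCCCCCCCCCCCCC[C@@H](O[Si](C)(C)C(C)(C)C)CC1(O)CC(=O)CC(=O)C1C(=O)OC | intermediate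
13 | methyl 2-[(2R)-2-[(tert-butyldimethylsilyl)oxy]heptadecyl]-4,6-dihydroxybenzoate | CCCCCCCCCCCCCCC[C@@H](O[Si](C)(C)C(C)(C)C)Cc1cc(O)cc(O)c1C(=O)OC | intermediate
14 | 2-[(2R)-2-[(tert-butyldimethylsilyl)oxy]heptadecyl]-4,6-dihydroxybenzoic acid | CCCCCCCCCCCCCCC[C@@H](O[Si](C)(C)C(C)(C)C)Cc1cc(O)cc(O)c1C(=O)O | intermediate
15 | 5-[(2R)-2-[(tert-butyldimethylsilyl)oxy]heptadecyl]benzene-1,3-diol | CCCCCCCCCCCCCCC[C@@H](O[Si](C)(C)C(C)(C)C)Cc1cc(O)cc(O)c1 | intermediate
16 | 5-[(2R)-2-hydroxyheptadecyl]benzene-1,3-diol | CCCCCCCCCCCCCCC[C@@H](O)Cc1cc(O)cc(O)c1 | target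

**Totals and risks**

Total step count: 9.
Longest linear sequence: 8 steps (steps 1–4 and 6–9 from palmitoyl chloride); step 5 is a one-step branch from dehydroacetic acid.

The three steps most likely to fail:

**Step 6 (polyanion acylation).** The strongly basic trianion may abstract an α-proton of amide 7, leading to β-elimination of silanolate or simple return of the amide, and the sparingly soluble trianion may acylate incompletely. The fallback replaces the acyl electrophile by an aldehyde, which adds polyanions faster than it enolizes. It sets out from 7, which is reduced with iBu2AlH (THF, −78 °C) to (3R)-3-[(tert-butyldimethylsilyl)oxy]octadecanal F1. Aldol addition of trianion 10 at its terminal carbon should give methyl (9R)-9-[(tert-butyldimethylsilyl)oxy]-7-hydroxy-3,5-dioxotetracosanoate F2 as an inconsequential mixture of C7 epimers. Dess–Martin periodinane oxidation of the C7 carbinol comes back to the route at 11.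

**Step 7 (aldol aromatization).** Closure may be diverted into Claisen cyclization or pyranone formation, the ester may be hydrolysed before the ring closes, or the silyloxy group may be eliminated through the C8 enolate. The fallback ties the carboxyl terminus into a 1,3-dioxin-4-one so that it cannot serve as an acyl acceptor, while the same ring bond is still formed by aldol closure. It sets out from 7. Commercial 2,2,6-trimethyl-4H-1,3-dioxin-4-one is C-acetylated through its lithium dienolate (LiN(SiMe3)2, then acetyl chloride) to 2,2-dimethyl-6-(2-oxopropyl)-4H-1,3-dioxin-4-one F3. The dianion of F3 (LiN(iPr)2, 2 equiv) is acylated by 7 to give 6-[(6R)-6-[(tert-butyldimethylsilyl)oxy]-2,4-dioxohenicosyl]-2,2-dimethyl-4H-1,3-dioxin-4-one F4. Triethylamine in CH2Cl2 should then bring about aldol aromatization to 5-[(2R)-2-[(tert-butyldimethylsilyl)oxy]heptadecyl]-7-hydroxy-2,2-dimethyl-4H-1,3-benzodioxin-4-one F5. Methanolysis of F5 with K2CO3 in MeOH comes back to the route at 13.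

**Step 8 (saponification and decarboxylation).** Hydroxide attack on the hindered, hydrogen-bonded ester may be so slow that silyl ether loss followed by lactonization, or air oxidation of the resorcinolate, intervenes first. The fallback never forms an ester. It sets out from 7, which acylates the dianion of acetylacetone (NaH, then n-BuLi, THF) to give (8R)-8-[(tert-butyldimethylsilyl)oxy]tricosane-2,4,6-trione F6. The trianion of F6 (LiN(iPr)2, 3 equiv) is carboxylated at its terminal methyl with CO2 to (9R)-9-[(tert-butyldimethylsilyl)oxy]-3,5,7-trioxotetracosanoic acid F7. In NaOAc buffer at about pH 5, F7 should close by the same C2–C7 aldol and come back to the route at acid 14, which loses CO2 on gentle warming to give 15.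

**Further compounds**

F1 | step 6 | (3R)-3-[(tert-butyldimethylsilyl)oxy]octadecanal | CCCCCCCCCCCCCCC[C@@H](O[Si](C)(C)C(C)(C)C)CC=O
F2 | step 6 | methyl (9R)-9-[(tert-butyldimethylsilyl)oxy]-7-hydroxy-3,5-dioxotetracosanoate (C7 epimers) | CCCCCCCCCCCCCCC[C@@H](O[Si](C)(C)C(C)(C)C)CC(O)CC(=O)CC(=O)CC(=O)OC
F3 | step 7 | 2,2-dimethyl-6-(2-oxopropyl)-4H-1,3-dioxin-4-one | CC(=O)CC1=CC(=O)OC(C)(C)O1
F4 | step 7 | 6-[(6R)-6-[(tert-butyldimethylsilyl)oxy]-2,4-dioxohenicosyl]-2,2-dimethyl-4H-1,3-dioxin-4-one | CCCCCCCCCCCCCCC[C@@H](O[Si](C)(C)C(C)(C)C)CC(=O)CC(=O)CC1=CC(=O)OC(C)(C)O1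
F5 | step 7 | 5-[(2R)-2-[(tert-butyldimethylsilyl)oxy]heptadecyl]-7-hydroxy-2,2-dimethyl-4H-1,3-benzodioxin-4-one | CCCCCCCCCCCCCCC[C@@H](O[Si](C)(C)C(C)(C)C)Cc1cc(O)cc2OC(C)(C)OC(=O)c12
F6 | step 8 | (8R)-8-[(tert-butyldimethylsilyl)oxy]tricosane-2,4,6-trione | CCCCCCCCCCCCCCC[C@@H](O[Si](C)(C)C(C)(C)C)CC(=O)CC(=O)CC(C)=O
F7 | step 8 | (9R)-9-[(tert-butyldimethylsilyl)oxy]-3,5,7-trioxotetracosanoic acid | CCCCCCCCCCCCCCC[C@@H](O[Si](C)(C)C(C)(C)C)CC(=O)CC(=O)CC(=O)CC(=O)O
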